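The target is a cyclohexene (ring C1–C6: C1 carries OH and the C7H2OBz arm, C2 OAc, C3 OBz, C6 OAc). Its only alkene, C4=C5, lies in the ring between the allylic carbinol carbons C3 and C6, so opening it leaves a chain C6–C1–C2–C3 with two vinyl ends whose C1/C2/C3 triad is C2/C3/C4 of D-mannose.
Retrosynthetic cuts, in order: the O2–acetyl bond and the C1/C2 diol (held as an acetonide); C4=C5 (ring-closing metathesis); then C5–C6 (vinyl Grignard), C1–C7 (formaldehyde aldol) and the two C–O bonds of the terminal sugar diol (diol to vinyl).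
Forward: mannose diacetonide is hydroxymethylated and vinylated, the three hydroxyls are acylated (Bz on O3 and O7, Ac on O6), the terminal diol becomes the second vinyl group, and the single carbocycle is then closed. Acetonide removal and acetylation of O2 finish the route.
Stereochemistry: C1, C2 and C3 come from D-mannose (the aldol keeps the sugar C2–O configuration), C6 from a chelation-controlled vinyl addition; the metathesis creates no stereocentre.

Key step: step 7

Remark: locants C1–C7 in the text are those of the target; carbohydrate names of acyclic intermediates use their own sugar locants (sugar C3 = target C6, sugar C4 = target C1, sugar C6 = target C3). Lactol 3 is an anomeric mixture, drawn as the α-anomer; either anomer serves.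

Step 1
Reactants: 1 2,3:5,6-di-O-isopropylidene-α-D-mannofuranose; 2 formaldehyde
Product: 3 2-C-(hydroxymethyl)-2,3:5,6-di-O-isopropylidene-D-mannofuranose
Conditions: 37% aq. HCHO, K2CO3, MeOH, 65 °C
Reagents that add atoms: formaldehyde (2), C=O
Why: Crossed aldol hydroxymethylation of the ring-opened aldehyde, in which K2CO3 enolises sugar C2, formaldehyde adds on the dioxolane face trans to the C4 side chain, and only this epimer can re-close to the cis-fused furanose lactol, so the quaternary centre (target C1) should form with the D-mannose C2–O configuration retained while the lactol form protects the product from Cannizzaro reduction.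

Step 2
Reactants: 3 2-C-(hydroxymethyl)-2,3:5,6-di-O-isopropylidene-D-mannofuranose; 4 vinylmagnesium bromide
Product: 5 (3S)-1,2-dideoxy-4-C-(hydroxymethyl)-4,5:7,8-di-O-isopropylidene-D-glycero-D-galacto-oct-1-enitol (triol)
Conditions: CH2=CHMgBr (6 equiv), THF, −20 °C → rt; then aq. NH4Cl
Reagents that add atoms: vinylmagnesium bromide (4), C=C[Mg]Br
Why: Grignard addition to the aldehyde released from the magnesium lactolate under Cram chelate control, where magnesium bridges the carbonyl oxygen and the dioxolane oxygen on the α-carbon, the dioxolane ring shields one face of this five-membered chelate and vinyl enters from the face of the CH2O arm, which should set C6 as S (O6 threo to O1, later trans on the ring); two further equivalents of reagent are consumed by the hydroxyl protons.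

Step 3
Reactants: 5 (3S)-1,2-dideoxy-4-C-(hydroxymethyl)-4,5:7,8-di-O-isopropylidene-D-glycero-D-galacto-oct-1-enitol; 6 benzoyl chloride
Product: 9 6-O-benzoyl-1,2-dideoxy-4-C-(hydroxymethyl)-4,5:7,8-di-O-isopropylidene-D-glycero-D-galacto-oct-1-enitol, via cyclic phenylboronate 7 (not isolated), via benzoylated phenylboronate 8 (not isolated)
Conditions: PhB(OH)2 (1.05 equiv), toluene, reflux (Dean–Stark); then BzCl, pyridine, DMAP (cat.), CH2Cl2, 0 °C → rt; then 30% H2O2, aq. NaHCO3, THF, 0 °C
Reagents that add atoms: benzoyl chloride (6), O=C(Cl)c1ccccc1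
Why: Transient boronate protection followed by acylation, in which the 1,3-diol formed by the C6 and C7 hydroxyls closes the favoured six-membered 1,3,2-dioxaborinane (any ring through O3 would be seven-membered), only the C3 hydroxyl is left for DMAP-catalysed benzoylation, and oxidative B–C cleavage then frees the 1,3-diol under conditions too mild to move the benzoate; no stereocentre is touched.

Step 4
Reactants: 9 6-O-benzoyl-1,2-dideoxy-4-C-(hydroxymethyl)-4,5:7,8-di-O-isopropylidene-D-glycero-D-galacto-oct-1-enitol; 6 benzoyl chloride; 10 acetic anhydride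
Product: 12 3-O-acetyl-6-O-benzoyl-4-C-(benzoyloxymethyl)-1,2-dideoxy-4,5:7,8-di-O-isopropylidene-D-glycero-D-galacto-oct-1-enitol, via dibenzoate alcohol 11 (not isolated)
Conditions: BzCl (1.1 equiv), pyridine, CH2Cl2, −20 → 0 °C; then Ac2O (3 equiv), DMAP (0.1 equiv), rt
Reagents that add atoms: benzoyl chloride (6), O=C(Cl)c1ccccc1; acetic anhydride (10), CC(=O)OC(C)=O
Why: Kinetic discrimination in acylation, since the primary C7 hydroxyl should take one equivalent of BzCl at low temperature much faster than the secondary allylic C6 hydroxyl beside the quaternary carbon, which is then acetylated in the same flask by DMAP-catalysed acyl transfer.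

Step 5
Reactants: 12 3-O-acetyl-6-O-benzoyl-4-C-(benzoyloxymethyl)-1,2-dideoxy-4,5:7,8-di-O-isopropylidene-D-glycero-D-galacto-oct-1-enitol
Product: 13 3-O-acetyl-6-O-benzoyl-4-C-(benzoyloxymethyl)-1,2-dideoxy-4,5-O-isopropylidene-D-glycero-D-galacto-oct-1-enitol (7,8-diol)
Conditions: AcOH/H2O (4:1), 40 °C
Reagents that add atoms: none
Why: Selective acid-catalysed acetal hydrolysis, because the terminal dioxolane ionises far faster than the internal one on the quaternary C1, which is hindered and inductively deactivated by three neighbouring acyloxy groups, and aqueous acetic acid neither cleaves nor moves the esters.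

Step 6
Reactants: 13 3-O-acetyl-6-O-benzoyl-4-C-(benzoyloxymethyl)-1,2-dideoxy-4,5-O-isopropylidene-D-glycero-D-galacto-oct-1-enitol
Product: 15 3-O-acetyl-6-O-benzoyl-4-C-(benzoyloxymethyl)-1,2,7,8-tetradeoxy-4,5-O-isopropylidene-D-galacto-octa-1,7-dienitol, via primary iodide 14 (not isolated)
Conditions: PPh3 (4 equiv), I2 (3 equiv), imidazole (4 equiv), toluene, 100 °C
Reagents that add atoms: none
Why: Garegg–Samuelsson conversion of a vicinal diol into an alkene, in which the primary hydroxyl becomes the iodide, the secondary oxygen an oxyphosphonium, and iodide-induced elimination expels Ph3PO to leave the terminal vinyl group (target C4 with its CH2 terminus); the medium is neutral towards esters and the stereocentre destroyed is not needed.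

Step 7
Reactants: 15 3-O-acetyl-6-O-benzoyl-4-C-(benzoyloxymethyl)-1,2,7,8-tetradeoxy-4,5-O-isopropylidene-D-galacto-octa-1,7-dienitol
Product: 16 [(1R,2S,3R,6S)-6-acetoxy-3-(benzoyloxy)-1,2-(isopropylidenedioxy)cyclohex-4-en-1-yl]methyl benzoate
Conditions: second-generation Grubbs catalyst (H2IMes)(PCy3)Cl2Ru=CHPh (5 mol %), CH2Cl2 (0.005 M), 40 °C
Reagents that add atoms: none
Why: Olefin metathesis by the Chauvin mechanism: the ruthenium benzylidene exchanges onto one terminal vinyl group, the new alkylidene adds across the other vinyl group to a ruthenacyclobutane, and cycloreversion releases ethene and the C4=C5 bond. The closest known reaction type is ring-closing metathesis of sugar-derived 1,7-dienes to conduritol-type polyoxygenated cyclohexenes. The six-membered carbocycle closes by joining the two alkene carbons C4 and C5 of the 1,7-diene, cis-fused to the existing dioxolane, and the ring alkene is necessarily Z. No stereocentre is created; C1, C2, C3 and C6 are carried through unchanged. The selectivity needed is cyclisation over cross-metathesis oligomerisation, which the dioxolane should secure by holding the C3 and C6 arms cis on one face so that both vinyl groups are within reach, supported by high dilution. Both alkenes are monosubstituted and every allylic oxygen is esterified or acetalised, so neither hydroxyl chelation of ruthenium nor hydride-mediated isomerisation of a free allylic alcohol can interfere.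

Step 8
Reactants: 16 [(1R,2S,3R,6S)-6-acetoxy-3-(benzoyloxy)-1,2-(isopropylidenedioxy)cyclohex-4-en-1-yl]methyl benzoate
Product: 17 [(1S,2S,3R,6S)-6-acetoxy-3-(benzoyloxy)-1,2-dihydroxycyclohex-4-en-1-yl]methyl benzoate
Conditions: TFA/H2O (9:1), 0 °C → rt
Reagents that add atoms: none
Why: Acid-catalysed hydrolysis of the cis-fused isopropylidene acetal, in which only the C–O bonds to the acetal carbon break, so the configurations at C1 and C2 are untouched and the esters and allylic C–O bonds should survive the short exposure at or below room temperature.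

Step 9
Reactants: 17 [(1S,2S,3R,6S)-6-acetoxy-3-(benzoyloxy)-1,2-dihydroxycyclohex-4-en-1-yl]methyl benzoate; 10 acetic anhydride
Product: 18 [(1R,2S,3R,6S)-2,6-diacetoxy-3-(benzoyloxy)-1-hydroxycyclohex-4-en-1-yl]methyl benzoate (target)
Conditions: Ac2O (1.5 equiv), pyridine, DMAP (cat.), CH2Cl2, 0 °C
Reagents that add atoms: acetic anhydride (10), CC(=O)OC(C)=O
Why: Pyridine/DMAP acetylation (nucleophilic acyl-transfer catalysis) should be selective for the secondary C2 hydroxyl, because the tertiary C1 hydroxyl, flanked by three substituted carbons, is acylated far more slowly under these mild conditions.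

Compound list
1 | 2,3:5,6-di-O-isopropylidene-α-D-mannofuranose | O[C@H]1O[C@H]([C@H]2COC(C)(C)O2)[C@@H]2OC(C)(C)O[C@H]12 | starting material
2 | formaldehyde | C=O | starting material
3 | 2-C-(hydroxymethyl)-2,3:5,6-di-O-isopropylidene-D-mannofuranose (α-anomer drawn) | O[C@H]1O[C@H]([C@H]2COC(C)(C)O2)[C@@H]2OC(C)(C)O[C@]12CO | intermediate
4 | vinylmagnesium bromide | C=C[Mg]Br | starting material
5 | (3S)-1,2-dideoxy-4-C-(hydroxymethyl)-4,5:7,8-di-O-isopropylidene-D-glycero-D-galacto-oct-1-enitol (triol: free OH on target C6, C7 and C3) | C=C[C@H](O)[C@@]1(CO)OC(C)(C)O[C@H]1[C@H](O)[C@H]1COC(C)(C)O1 | intermediate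
6 | benzoyl chloride | O=C(Cl)c1ccccc1 | starting material
7 | cyclic phenylboronate of triol 5 (2-phenyl-1,3,2-dioxaborinane over O6 and O7 of the target numbering; C3 hydroxyl free) | C=C[C@@H]1OB(c2ccccc2)OC[C@@]12OC(C)(C)O[C@H]2[C@H](O)[C@H]1COC(C)(C)O1 | intermediate
8 | C3-O-benzoate of phenylboronate 7 | C=C[C@@H]1OB(c2ccccc2)OC[C@@]12OC(C)(C)O[C@H]2[C@H](OC(=O)c2ccccc2)[C@H]1COC(C)(C)O1 | intermediate
9 | 6-O-benzoyl-1,2-dideoxy-4-C-(hydroxymethyl)-4,5:7,8-di-O-isopropylidene-D-glycero-D-galacto-oct-1-enitol (benzoate on target C3; C6 and C7 hydroxyls free) | C=C[C@H](O)[C@@]1(CO)OC(C)(C)O[C@H]1[C@H](OC(=O)c1ccccc1)[C@H]1COC(C)(C)O1 | intermediate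
10 | acetic anhydride | CC(=O)OC(C)=O | starting material
11 | 6-O-benzoyl-4-C-(benzoyloxymethyl)-1,2-dideoxy-4,5:7,8-di-O-isopropylidene-D-glycero-D-galacto-oct-1-enitol (benzoates on target C3 and C7; C6 hydroxyl free) | C=C[C@H](O)[C@@]1(COC(=O)c2ccccc2)OC(C)(C)O[C@H]1[C@H](OC(=O)c1ccccc1)[C@H]1COC(C)(C)O1 | intermediate
12 | 3-O-acetyl-6-O-benzoyl-4-C-(benzoyloxymethyl)-1,2-dideoxy-4,5:7,8-di-O-isopropylidene-D-glycero-D-galacto-oct-1-enitol | C=C[C@H](OC(C)=O)[C@@]1(COC(=O)c2ccccc2)OC(C)(C)O[C@H]1[C@H](OC(=O)c1ccccc1)[C@H]1COC(C)(C)O1 | intermediate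
13 | 3-O-acetyl-6-O-benzoyl-4-C-(benzoyloxymethyl)-1,2-dideoxy-4,5-O-isopropylidene-D-glycero-D-galacto-oct-1-enitol (terminal 7,8-diol) | C=C[C@H](OC(C)=O)[C@@]1(COC(=O)c2ccccc2)OC(C)(C)O[C@H]1[C@H](OC(=O)c1ccccc1)[C@H](O)CO | intermediate
14 | 3-O-acetyl-6-O-benzoyl-4-C-(benzoyloxymethyl)-1,2,8-trideoxy-8-iodo-4,5-O-isopropylidene-D-glycero-D-galacto-oct-1-enitol (primary iodide) | C=C[C@H](OC(C)=O)[C@@]1(COC(=O)c2ccccc2)OC(C)(C)O[C@H]1[C@H](OC(=O)c1ccccc1)[C@H](O)CI | intermediate
15 | 3-O-acetyl-6-O-benzoyl-4-C-(benzoyloxymethyl)-1,2,7,8-tetradeoxy-4,5-O-isopropylidene-D-galacto-octa-1,7-dienitol (numbered from the acetate end; target locants 1R,2S,3R,6S) | C=C[C@H](OC(C)=O)[C@@]1(COC(=O)c2ccccc2)OC(C)(C)O[C@H]1[C@H](OC(=O)c1ccccc1)C=C | intermediate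
16 | [(1R,2S,3R,6S)-6-acetoxy-3-(benzoyloxy)-1,2-(isopropylidenedioxy)cyclohex-4-en-1-yl]methyl benzoate | CC(=O)O[C@H]1C=C[C@@H](OC(=O)c2ccccc2)[C@@H]2OC(C)(C)O[C@]12COC(=O)c1ccccc1 | intermediate
17 | [(1S,2S,3R,6S)-6-acetoxy-3-(benzoyloxy)-1,2-dihydroxycyclohex-4-en-1-yl]methyl benzoate | CC(=O)O[C@H]1C=C[C@@H](OC(=O)c2ccccc2)[C@H](O)[C@@]1(O)COC(=O)c1ccccc1 | intermediate
18 | [(1R,2S,3R,6S)-2,6-diacetoxy-3-(benzoyloxy)-1-hydroxycyclohex-4-en-1-yl]methyl benzoate (CNP0221209.1) | CC(=O)O[C@H]1C=C[C@@H](OC(=O)c2ccccc2)[C@H](OC(C)=O)[C@@]1(O)COC(=O)c1ccccc1 | target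

Total step count: 9. Longest linear sequence: 9 steps (1 to 18).

Steps most likely to fail

Step 2. The vinyl addition may show poor facial selectivity if an open Felkin–Anh pathway or direction by the C7 alkoxide competes with the α-chelate, and retro-aldol loss of formaldehyde from the β-alkoxy aldehyde may erode material. The fallback sets out from lactol 3 and reverses the roles of nucleophile and resident group. Chemoselective lactol oxidation (NIS, Bu4NI, CH2Cl2, rt) should give 2-C-(hydroxymethyl)-2,3:5,6-di-O-isopropylidene-D-mannono-1,4-lactone F1. Addition of CH2=CHMgBr (2.2 equiv, THF, −78 °C) should stop at the 1-C-vinyl hemiketal, 1,2-dideoxy-4-C-(hydroxymethyl)-4,5:7,8-di-O-isopropylidene-D-manno-oct-1-en-3-ulofuranose F2. Luche reduction (NaBH4, CeCl3·7H2O, MeOH, −40 → 0 °C) of its open-chain vinyl ketone form then delivers hydride instead of vinyl to C6. With the C1–O bond anti to the incoming hydride (Felkin–Anh), hydride passes the CH2O arm and O6 ends threo to O1, so a substrate bias that misdirects the Grignard addition should work in favour here. The fallback returns to the route at triol 5.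

Step 3. Regiocontrol may be lost if the boronate exchanges under the acylation conditions and lets benzoyl onto O6 or O7, and the oxidative deboronation may be sluggish or accompanied by acyl migration. The fallback sets out from triol 5 and uses an isolable 1,3-diol protecting group. tBu2Si(OTf)2 with 2,6-lutidine (CH2Cl2, 0 °C) should close the six-membered O6,O7-di-tert-butylsilylene derivative of 5, F3. BzCl, DMAP and pyridine should then give its C3-O-benzoate F4, and HF·pyridine (THF, 0 °C) should remove the silylene without touching ester or acetonides. The fallback returns to the route at diol 9.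

Step 6. Under hot imidazole and iodide the C3 benzoate may migrate to the neighbouring free secondary hydroxyl, or take part as a neighbouring group, before olefination is complete. The fallback sets out from diol 13 and uses a Corey–Winter sequence. 1,1'-Thiocarbonyldiimidazole (toluene, 80 °C) should convert the diol rapidly into the cyclic 7,8-thionocarbonate of 13, F5, so that no free hydroxyl remains beside the benzoate. P(OMe)3 at 110 °C should then extrude sulfur and CO2 to give the terminal alkene. The fallback returns to the route at diene 15.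

Further compounds
F1 | step 2 | 2-C-(hydroxymethyl)-2,3:5,6-di-O-isopropylidene-D-mannono-1,4-lactone | O=C1O[C@H]([C@H]2COC(C)(C)O2)[C@@H]2OC(C)(C)O[C@]12CO
F2 | step 2 | 1,2-dideoxy-4-C-(hydroxymethyl)-4,5:7,8-di-O-isopropylidene-D-manno-oct-1-en-3-ulofuranose (anomeric mixture) | C=CC1(O)O[C@H]([C@H]2COC(C)(C)O2)[C@@H]2OC(C)(C)O[C@]12CO
F3 | step 3 | O6,O7-di-tert-butylsilylene derivative of triol 5 (1,3,2-dioxasilinane; C3 hydroxyl free) | C=C[C@@H]1O[Si](C(C)(C)C)(C(C)(C)C)OC[C@@]12OC(C)(C)O[C@H]2[C@H](O)[C@H]1COC(C)(C)O1
F4 | step 3 | C3-O-benzoate of silylene F3 | C=C[C@@H]1O[Si](C(C)(C)C)(C(C)(C)C)OC[C@@]12OC(C)(C)O[C@H]2[C@H](OC(=O)c2ccccc2)[C@H]1COC(C)(C)O1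
F5 | step 6 | cyclic 7,8-thionocarbonate of diol 13 | C=C[C@H](OC(C)=O)[C@@]1(COC(=O)c2ccccc2)OC(C)(C)O[C@H]1[C@H](OC(=O)c1ccccc1)[C@H]1COC(=S)O1
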